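**Strategy.** Ring B (B1 carbonyl-bearing, B2 hydroxyl, B4 ester oxygen, B6 methyl) is not bought as an orsellinate but built onto the ring C ester. Cutting B2–B3, B4–B5 and B1–B2 leaves two pieces: the ring C aryl ester of (E)-5-diazo-3-methyl-4-oxopent-2-enoic acid and (triisopropylsilyloxy)acetylene. One photochemical benzannulation joins them and closes ring B, exploiting its resorcinol pattern: B1 arrives already carrying the ester to ring C and B6 its methyl, while the two meta oxygens emerge differentiated, B2 as a chelated free phenol and B4 as a silyl ether. Freeing B4 alone allows acylation with the benzyl-protected ring A acid, and a single hydrogenolysis then releases the tridepside.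

Key step: step 8

Remarks on the chemistry:
- Ring A is the dimethoxy ring, ring B the central ring, ring C the ring with the free carboxylic acid; the target has no stereocentre, and the only stereo-element in the route is the E alkene of the enoate.
- The enoate is built E (ester trans to the diazoacetyl group): in the Z isomer the ketene would lie next to the ester carbonyl and could close to a 6-aryloxy-2-pyranone, and the ester would point inward in the carbocyclic ring closure.
- The diazo group is introduced by diazo transfer, because diazomethane would add as a dipole to the electron-poor alkene.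
- In the key step the Wolff shift also moves the alkenyl carbon from the ketone carbon to the diazo carbon, so B5–B6 arises from this 1,2-shift; B2–B3, B4–B5 and B1–B2 are the bonds made between previously unconnected atoms.
- 3-Phenylisoxazole, (triphenylphosphoranylidene)ketene and butane-2,3-dione are taken as commercial.

**Route**

Step 1
Reactants: 1 orsellinic acid (2,4-dihydroxy-6-methylbenzoic acid)
Product: 2 benzyl 2,4-dihydroxy-6-methylbenzoate
Conditions: BnBr (1.05 equiv), KHCO3, DMF, rt to 40 °C
Reagents that add atoms: benzyl bromide, BrCc1ccccc1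
Why: Carboxylate O-alkylation (SN2); hydrogencarbonate ionises only the carboxylic acid, so both phenols stay free, and the mild temperature avoids decarboxylation.

Step 2
Reactants: 2 benzyl 2,4-dihydroxy-6-methylbenzoate
Product: 3 benzyl 4-(allyloxy)-2-hydroxy-6-methylbenzoate
Conditions: allyl bromide (1.05 equiv), K2CO3, acetone, reflux
Reagents that add atoms: allyl bromide, C=CCBr
Why: Williamson etherification; the 4-hydroxyl is the unchelated, more acidic phenol, whereas the 2-hydroxyl is tied up in a hydrogen bond to the ester carbonyl, so one equivalent of halide should react at O4 only.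

Step 3
Reactants: 3 benzyl 4-(allyloxy)-2-hydroxy-6-methylbenzoate
Product: 4 benzyl 4-(allyloxy)-2-(benzyloxy)-6-methylbenzoate
Conditions: BnBr, K2CO3, Bu4NI (cat.), DMF, 60 °C
Reagents that add atoms: benzyl bromide, BrCc1ccccc1
Why: Williamson etherification under more forcing conditions benzylates the remaining chelated phenol; allyl ether and benzyl ester are inert.

Step 4
Reactants: 4 benzyl 4-(allyloxy)-2-(benzyloxy)-6-methylbenzoate
Product: 5 benzyl 2-(benzyloxy)-4-hydroxy-6-methylbenzoate
Conditions: Pd(PPh3)4 (cat.), morpholine, THF, rt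
Reagents that add atoms: none
Why: Tsuji–Trost deallylation; zerovalent palladium ionises the aryl allyl ether to a pi-allyl complex that morpholine captures, while benzyl ether and benzyl ester are untouched in the absence of hydrogen.

Step 5
Reactants: 5 benzyl 2-(benzyloxy)-4-hydroxy-6-methylbenzoate; 6 (triphenylphosphoranylidene)ketene; 7 butane-2,3-dione
Product: 9 benzyl 2-(benzyloxy)-6-methyl-4-{[(2E)-3-methyl-4-oxopent-2-enoyl]oxy}benzoate, via aryl ester ylide 8 (not isolated)
Conditions: 6 (1.1 equiv), toluene, 80 °C; then 7 (3 equiv), 80 °C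
Reagents that add atoms: none
Why: Addition of the phenol to the cumulated ylide gives a stabilised ester ylide that olefinates one activated carbonyl of the 1,2-diketone (addition–Wittig sequence of the Bestmann ylide); the stabilised ylide should deliver the E alkene (ester trans to acetyl), and excess diketone suppresses double olefination.

Step 6
Reactants: 9 benzyl 2-(benzyloxy)-6-methyl-4-{[(2E)-3-methyl-4-oxopent-2-enoyl]oxy}benzoate
Product: 12 benzyl 2-(benzyloxy)-4-{[(2E)-5-diazo-3-methyl-4-oxopent-2-enoyl]oxy}-6-methylbenzoate, via lithium enolate 10 (not isolated), via trifluoroacetyl diketone 11 (not isolated)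
Conditions: LiN(SiMe3)2, THF, −78 °C (9 added to the base); CF3CO2CH2CF3, −78 °C; dilute HCl work-up; then 4-acetamidobenzenesulfonyl azide, Et3N, H2O (1 equiv), MeCN, rt
Reagents that add atoms: 4-acetamidobenzenesulfonyl azide, CC(=O)Nc1ccc(cc1)S(=O)(=O)N=[N+]=[N-]
Why: Danheiser detrifluoroacetylative diazo transfer; kinetic deprotonation of the acetyl methyl group at low temperature, Claisen trifluoroacetylation, then attack of the sulfonyl azide on the activated methylene with loss of the trifluoroacetyl group should give the diazo ketone with the E alkene intact.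

Step 7
Reactants: 13 3-phenylisoxazole; 14 triisopropylsilyl trifluoromethanesulfonate
Product: 17 (triisopropylsilyloxy)acetylene, via 5-lithio-3-phenylisoxazole 15 (not isolated), via lithium ethynolate 16 (not isolated)
Conditions: n-BuLi (1.0 equiv), THF, −78 to −20 °C; then 14, −78 to 0 °C; pentane, filtration, short-path distillation
Reagents that add atoms: none
Why: Lithiation at C5 of the isoxazole triggers fragmentation to benzonitrile and the ynolate (Schöllkopf ynolate generation), and the bulky, hard silyl triflate should silylate the ynolate on oxygen as in the Kowalski preparation of ynol silyl ethers.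

Step 8
Reactants: 12 benzyl 2-(benzyloxy)-4-{[(2E)-5-diazo-3-methyl-4-oxopent-2-enoyl]oxy}-6-methylbenzoate; 17 (triisopropylsilyloxy)acetylene
Product: 22 benzyl 2-(benzyloxy)-4-({2-hydroxy-6-methyl-4-[(triisopropylsilyl)oxy]benzoyl}oxy)-6-methylbenzoate, via vinylketene 18 (not isolated), via siloxycyclobutenone 19 (not isolated), via dienylketene 20 (not isolated), via cyclohexadienone 21 (not isolated)
Conditions: 17 (2.5 equiv), degassed ClCH2CH2Cl, hν (medium-pressure Hg lamp, uranium-glass filter, >340 nm), rt; then 80 °C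
Reagents that add atoms: none
Why: This is the Danheiser benzannulation in its photochemical Wolff form, known for alpha,beta-unsaturated diazo ketones and siloxyalkynes: light expels N2 from 12 and the alkenyl group shifts to the former diazo carbon, giving vinylketene 18. The ketene carbonyl carbon (future B2) bonds to the nucleophilic terminal carbon of 17 (B3) and the ketene alpha carbon (B5) to the silyloxy carbon (B4) in a [2+2] cycloaddition that gives the 4-alkenylcyclobutenone 19. Four-electron electrocyclic opening (light or 80 °C) gives dienylketene 20, and ring B is closed by six-electron electrocyclisation between B2 and B1, after which cyclohexadienone 21 tautomerises to the phenol. No stereocentre remains, since those at the ring carbon of 19 and at B1 of 21 are transient. The selectivity needed is regiochemical and is set by the polarity of the ynol ether, which places the silyloxy carbon meta to the new hydroxyl; the E alkene keeps the ester away from the ketene, so closure onto the ester carbonyl cannot compete and only hydrogen points inward in the ring closure. Filtered light excites the diazo ketone but not the aryl esters, which avoids photo-Fries rearrangement, and the chelated B2 phenol is a poor trap for ketene.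

Step 9
Reactants: 22 benzyl 2-(benzyloxy)-4-({2-hydroxy-6-methyl-4-[(triisopropylsilyl)oxy]benzoyl}oxy)-6-methylbenzoate
Product: 23 benzyl 2-(benzyloxy)-4-[(2,4-dihydroxy-6-methylbenzoyl)oxy]-6-methylbenzoate
Conditions: Bu4NF, AcOH, THF, 0 °C
Reagents that add atoms: none
Why: Fluoride-mediated cleavage of the aryl silyl ether; acetic acid buffers the phenoxide so that the aryl ester link should be neither cleaved nor transposed.

Step 10
Reactants: 24 2,3-dimethoxytoluene
Product: 26 3,4-dimethoxy-5-methylphenol, via arylboronate 25 (not isolated)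
Conditions: [Ir(OMe)(cod)]2 (cat.), 4,4'-di-tert-butyl-2,2'-bipyridine, B2pin2 (0.6 equiv), THF, 80 °C; then aq. H2O2, NaOH, 0 °C to rt
Reagents that add atoms: hydrogen peroxide, OO
Why: Sterically controlled iridium-catalysed C–H borylation reaches the only C–H flanked by two hydrogens (C5), a position electrophilic substitution would not choose, and oxidation of the C–B bond gives the phenol (one-pot borylation–oxidation).

Step 11
Reactants: 26 3,4-dimethoxy-5-methylphenol
Product: 27 5-(benzyloxy)-1,2-dimethoxy-3-methylbenzene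
Conditions: BnBr, K2CO3, acetone, reflux
Reagents that add atoms: benzyl bromide, BrCc1ccccc1
Why: Williamson etherification of the only phenol.

Step 12
Reactants: 27 5-(benzyloxy)-1,2-dimethoxy-3-methylbenzene
Product: 28 6-(benzyloxy)-3,4-dimethoxy-2-methylbenzaldehyde
Conditions: POCl3, DMF, 0 to 70 °C; then aq. NaOAc
Reagents that add atoms: N,N-dimethylformamide, CN(C)C=O; water, O
Why: Vilsmeier–Haack formylation; the chloroiminium ion should attack the carbon para to the coplanar methoxy group and ortho to the benzyloxy group (the reactive site of a 1,2,4-trialkoxybenzene, as with orcinol dimethyl ether), not the carbon between two oxygens.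

Step 13
Reactants: 28 6-(benzyloxy)-3,4-dimethoxy-2-methylbenzaldehyde
Product: 29 6-(benzyloxy)-3,4-dimethoxy-2-methylbenzoic acid
Conditions: NaClO2, NaH2PO4, 2-methyl-2-butene, t-BuOH/THF/H2O, rt
Reagents that add atoms: sodium chlorite, [Na+].[O-]Cl=O
Why: Pinnick oxidation of the hindered aldehyde; the alkene removes hypochlorous acid before it can chlorinate the electron-rich ring.

Step 14
Reactants: 29 6-(benzyloxy)-3,4-dimethoxy-2-methylbenzoic acid; 23 benzyl 2-(benzyloxy)-4-[(2,4-dihydroxy-6-methylbenzoyl)oxy]-6-methylbenzoate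
Product: 31 benzyl 4-{[4-{[6-(benzyloxy)-3,4-dimethoxy-2-methylbenzoyl]oxy}-2-hydroxy-6-methylbenzoyl]oxy}-2-(benzyloxy)-6-methylbenzoate, via acid chloride 30 (not isolated)
Conditions: (COCl)2, cat. DMF, CH2Cl2, 0 °C to rt, evaporate; then 23, pyridine, cat. DMAP, CH2Cl2, 0 °C to rt
Reagents that add atoms: none
Why: Acid chloride formation followed by DMAP-catalysed nucleophilic acyl substitution; the free B4 hydroxyl should react, since the B2 hydroxyl is hydrogen-bonded to and flanked by its ester carbonyl, and the bulky 2,6-disubstituted acyl chloride reinforces this preference.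

Step 15
Reactants: 31 benzyl 4-{[4-{[6-(benzyloxy)-3,4-dimethoxy-2-methylbenzoyl]oxy}-2-hydroxy-6-methylbenzoyl]oxy}-2-(benzyloxy)-6-methylbenzoate
Product: 32 2-hydroxy-4-({2-hydroxy-4-[(6-hydroxy-3,4-dimethoxy-2-methylbenzoyl)oxy]-6-methylbenzoyl}oxy)-6-methylbenzoic acid (CNP0139469.0)
Conditions: H2 (1 atm), 10% Pd/C, EtOAc, rt
Reagents that add atoms: none
Why: Catalytic hydrogenolysis removes the benzyl ester and both benzyl ethers; aryl ester links, methyl ethers and arenes are inert under these conditions.

**Compound list**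

1 | orsellinic acid | Cc1cc(O)cc(O)c1C(=O)O | starting material
2 | benzyl 2,4-dihydroxy-6-methylbenzoate | Cc1cc(O)cc(O)c1C(=O)OCc1ccccc1 | intermediate
3 | benzyl 4-(allyloxy)-2-hydroxy-6-methylbenzoate | Cc1cc(OCC=C)cc(O)c1C(=O)OCc1ccccc1 | intermediate
4 | benzyl 4-(allyloxy)-2-(benzyloxy)-6-methylbenzoate | Cc1cc(OCC=C)cc(OCc2ccccc2)c1C(=O)OCc1ccccc1 | intermediate
5 | benzyl 2-(benzyloxy)-4-hydroxy-6-methylbenzoate | Cc1cc(O)cc(OCc2ccccc2)c1C(=O)OCc1ccccc1 | intermediate
6 | (triphenylphosphoranylidene)ketene | O=C=C=P(c1ccccc1)(c1ccccc1)c1ccccc1 | starting material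
7 | butane-2,3-dione | CC(=O)C(C)=O | starting material
8 | benzyl 2-(benzyloxy)-6-methyl-4-{[(triphenylphosphoranylidene)acetyl]oxy}benzoate | Cc1cc(OC(=O)C=P(c2ccccc2)(c2ccccc2)c2ccccc2)cc(OCc2ccccc2)c1C(=O)OCc1ccccc1 | intermediate (not isolated)
9 | benzyl 2-(benzyloxy)-6-methyl-4-{[(2E)-3-methyl-4-oxopent-2-enoyl]oxy}benzoate | CC(=O)/C(C)=C/C(=O)Oc1cc(C)c(C(=O)OCc2ccccc2)c(OCc2ccccc2)c1 | intermediate
10 | lithium enolate of 9 at the acetyl group | [Li+].[O-]C(=C)/C(C)=C/C(=O)Oc1cc(C)c(C(=O)OCc2ccccc2)c(OCc2ccccc2)c1 | intermediate (not isolated)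
11 | benzyl 2-(benzyloxy)-6-methyl-4-{[(2E)-7,7,7-trifluoro-3-methyl-4,6-dioxohept-2-enoyl]oxy}benzoate | O=C(CC(=O)C(F)(F)F)/C(C)=C/C(=O)Oc1cc(C)c(C(=O)OCc2ccccc2)c(OCc2ccccc2)c1 | intermediate (not isolated)
12 | benzyl 2-(benzyloxy)-4-{[(2E)-5-diazo-3-methyl-4-oxopent-2-enoyl]oxy}-6-methylbenzoate | [N-]=[N+]=CC(=O)/C(C)=C/C(=O)Oc1cc(C)c(C(=O)OCc2ccccc2)c(OCc2ccccc2)c1 | intermediate
13 | 3-phenylisoxazole | c1ccc(cc1)-c1ccon1 | starting material
14 | triisopropylsilyl trifluoromethanesulfonate | CC(C)[Si](OS(=O)(=O)C(F)(F)F)(C(C)C)C(C)C | starting material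
15 | 5-lithio-3-phenylisoxazole | [Li]c1cc(-c2ccccc2)no1 | intermediate (not isolated)
16 | lithium ethynolate | [Li+].[O-]C#C | intermediate (not isolated)
17 | (triisopropylsilyloxy)acetylene | C#CO[Si](C(C)C)(C(C)C)C(C)C | intermediate
18 | ring C aryl (2E)-3-methyl-5-oxopenta-2,4-dienoate (vinylketene) | O=C=C/C(C)=C/C(=O)Oc1cc(C)c(C(=O)OCc2ccccc2)c(OCc2ccccc2)c1 | intermediate (not isolated)
19 | ring C aryl (2E)-3-[4-oxo-2-(triisopropylsilyloxy)cyclobut-2-en-1-yl]but-2-enoate (racemic at the ring carbon) | O=C1C=C(O[Si](C(C)C)(C(C)C)C(C)C)C1/C(C)=C/C(=O)Oc1cc(C)c(C(=O)OCc2ccccc2)c(OCc2ccccc2)c1 | intermediate (not isolated)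
20 | ring C aryl (2E,4E)-3-methyl-7-oxo-5-(triisopropylsilyloxy)hepta-2,4,6-trienoate (dienylketene, ketene arm cis to the C3 arm) | O=C=C/C(O[Si](C(C)C)(C(C)C)C(C)C)=C\C(C)=C\C(=O)Oc1cc(C)c(C(=O)OCc2ccccc2)c(OCc2ccccc2)c1 | intermediate (not isolated)
21 | ring C aryl 2-methyl-6-oxo-4-(triisopropylsilyloxy)cyclohexa-2,4-diene-1-carboxylate (racemic) | O=C1C=C(O[Si](C(C)C)(C(C)C)C(C)C)C=C(C)C1C(=O)Oc1cc(C)c(C(=O)OCc2ccccc2)c(OCc2ccccc2)c1 | intermediate (not isolated)
22 | benzyl 2-(benzyloxy)-4-({2-hydroxy-6-methyl-4-[(triisopropylsilyl)oxy]benzoyl}oxy)-6-methylbenzoate | Cc1cc(O[Si](C(C)C)(C(C)C)C(C)C)cc(O)c1C(=O)Oc1cc(C)c(C(=O)OCc2ccccc2)c(OCc2ccccc2)c1 | intermediate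
23 | benzyl 2-(benzyloxy)-4-[(2,4-dihydroxy-6-methylbenzoyl)oxy]-6-methylbenzoate | Cc1cc(O)cc(O)c1C(=O)Oc1cc(C)c(C(=O)OCc2ccccc2)c(OCc2ccccc2)c1 | intermediate
24 | 2,3-dimethoxytoluene | COc1cccc(C)c1OC | starting material
25 | 2-(3,4-dimethoxy-5-methylphenyl)-4,4,5,5-tetramethyl-1,3,2-dioxaborolane | COc1cc(B2OC(C)(C)C(C)(C)O2)cc(C)c1OC | intermediate (not isolated)
26 | 3,4-dimethoxy-5-methylphenol | COc1cc(O)cc(C)c1OC | intermediate
27 | 5-(benzyloxy)-1,2-dimethoxy-3-methylbenzene | COc1cc(OCc2ccccc2)cc(C)c1OC | intermediate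
28 | 6-(benzyloxy)-3,4-dimethoxy-2-methylbenzaldehyde | COc1cc(OCc2ccccc2)c(C=O)c(C)c1OC | intermediate
29 | 6-(benzyloxy)-3,4-dimethoxy-2-methylbenzoic acid | COc1cc(OCc2ccccc2)c(C(=O)O)c(C)c1OC | intermediate
30 | 6-(benzyloxy)-3,4-dimethoxy-2-methylbenzoyl chloride | COc1cc(OCc2ccccc2)c(C(=O)Cl)c(C)c1OC | intermediate (not isolated)
31 | benzyl 4-{[4-{[6-(benzyloxy)-3,4-dimethoxy-2-methylbenzoyl]oxy}-2-hydroxy-6-methylbenzoyl]oxy}-2-(benzyloxy)-6-methylbenzoate | COc1cc(OCc2ccccc2)c(C(=O)Oc2cc(C)c(C(=O)Oc3cc(C)c(C(=O)OCc4ccccc4)c(OCc4ccccc4)c3)c(O)c2)c(C)c1OC | intermediate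
32 | 2-hydroxy-4-({2-hydroxy-4-[(6-hydroxy-3,4-dimethoxy-2-methylbenzoyl)oxy]-6-methylbenzoyl}oxy)-6-methylbenzoic acid (CNP0139469.0) | COc1cc(O)c(C(=O)Oc2cc(C)c(C(=O)Oc3cc(C)c(C(=O)O)c(O)c3)c(O)c2)c(C)c1OC | target

**Step count and risk**

Total steps: 15. Longest linear sequence: 10 (steps 1–6, 8, 9, 14, 15). Step 7 and steps 10–13 are side branches.

Steps most likely to fail:

1. Step 8. The alkene may photoisomerise, after which the ketene can close onto its own ester carbonyl. The diazo ketone may add as a dipole to the electron-poor alkene of a second molecule, or the ketene may oligomerise faster than it is captured by the ynol ether. In that case ring B would be taken from orsellinic acid by classical esterification. Compound 1 is silylated (i-Pr3SiCl, imidazole, DMF) at the carboxyl group and at the unchelated 4-hydroxyl to give triisopropylsilyl 2-hydroxy-6-methyl-4-[(triisopropylsilyl)oxy]benzoate F1. The silyl ester alone is cleaved (K2CO3, MeOH–H2O, 0 °C) to give 2-hydroxy-6-methyl-4-[(triisopropylsilyl)oxy]benzoic acid F2. F2 is then esterified with phenol 5 (DCC, cat. DMAP, toluene, chelated hydroxyl left free), which rejoins the route at 22.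

2. Step 6. The lithium enolate may add in conjugate fashion to unreacted 9 or attack the aryl ester, or the base may deprotonate the C3 methyl group. In that case the diazo group would be installed before the aryl ester exists. Compounds 6 and 7 with 2-(trimethylsilyl)ethanol should give, by the same addition–Wittig sequence, 2-(trimethylsilyl)ethyl (2E)-3-methyl-4-oxopent-2-enoate F3. The same detrifluoroacetylative diazo transfer, now on a robust alkyl ester, gives 2-(trimethylsilyl)ethyl (2E)-5-diazo-3-methyl-4-oxopent-2-enoate F4. Bu4NF (THF, 0 °C) followed by a pH 4 buffer releases (2E)-5-diazo-3-methyl-4-oxopent-2-enoic acid F5. F5 is coupled at once with 5 (DCC, cat. DMAP, CH2Cl2, 0 °C), which rejoins the route at 12.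

3. Step 7. The ynolate may be silylated on carbon to a silylketene, the organolithium or the ynolate may add to the benzonitrile formed, or the volatile, acid-sensitive ynol ether may be lost on isolation. In that case a non-volatile C-silylated ynol ether would be used. Ethynyltrimethylsilane is lithiated (n-BuLi), oxidised to the ynolate with LiOOt-Bu (Julia oxidation) and O-silylated with 14 to give triisopropyl{[(trimethylsilyl)ethynyl]oxy}silane F6. Benzannulation of 12 with F6 under the conditions of step 8 should give benzyl 2-(benzyloxy)-4-({2-hydroxy-6-methyl-4-[(triisopropylsilyl)oxy]-3-(trimethylsilyl)benzoyl}oxy)-6-methylbenzoate F7. Ipso-protodesilylation at the doubly oxygen-activated B3 (CF3CO2H, CH2Cl2, 0 °C) then rejoins the route at 22.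

**Further compounds**

F1 | step 8 | triisopropylsilyl 2-hydroxy-6-methyl-4-[(triisopropylsilyl)oxy]benzoate | Cc1cc(O[Si](C(C)C)(C(C)C)C(C)C)cc(O)c1C(=O)O[Si](C(C)C)(C(C)C)C(C)C
F2 | step 8 | 2-hydroxy-6-methyl-4-[(triisopropylsilyl)oxy]benzoic acid | Cc1cc(O[Si](C(C)C)(C(C)C)C(C)C)cc(O)c1C(=O)O
F3 | step 6 | 2-(trimethylsilyl)ethyl (2E)-3-methyl-4-oxopent-2-enoate | CC(=O)/C(C)=C/C(=O)OCC[Si](C)(C)C
F4 | step 6 | 2-(trimethylsilyl)ethyl (2E)-5-diazo-3-methyl-4-oxopent-2-enoate | [N-]=[N+]=CC(=O)/C(C)=C/C(=O)OCC[Si](C)(C)C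
F5 | step 6 | (2E)-5-diazo-3-methyl-4-oxopent-2-enoic acid | [N-]=[N+]=CC(=O)/C(C)=C/C(=O)O
F6 | step 7 | triisopropyl{[(trimethylsilyl)ethynyl]oxy}silane | C[Si](C)(C)C#CO[Si](C(C)C)(C(C)C)C(C)C
F7 | step 7 | benzyl 2-(benzyloxy)-4-({2-hydroxy-6-methyl-4-[(triisopropylsilyl)oxy]-3-(trimethylsilyl)benzoyl}oxy)-6-methylbenzoate | Cc1cc(O[Si](C(C)C)(C(C)C)C(C)C)c([Si](C)(C)C)c(O)c1C(=O)Oc1cc(C)c(C(=O)OCc2ccccc2)c(OCc2ccccc2)c1
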